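**Plan**

- Cuts: the 1,2-dione is traced back to a diarylalkyne, cut at C8–C(sp) into an 8-iodoflavan and alkyne 12. The flavan is then opened at C4–C4a (after restoring a C3=C4 double bond), at O1–C2 and at C2–C(alkyne).
- Forward order: aldehyde 2 → propargylic carbinol → aryl ether (O1–C2) → pyran ring by closure of C4–C4a (the only ring made) → saturation of C3=C4 → iodination and alkynylation at C8 → oxidation to the dione → deprotection.
- Enabling feature: C4–C4a joins the pyran ring to the A ring. In the open precursor that ring is a 3,5-bis(benzyloxy)phenyl ether whose two carbons ortho to O1 (the future C4a and C8) are equivalent, each ortho and para to a benzyloxy group, so 6-endo attack on the alkyne can give only one chromene.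
- Stereochemistry: the single stereocentre C2 (S) is set as a carbinol by catalyst-controlled alkynylation of 2 and inverted once in the Mitsunobu etherification. No bond to it is broken afterwards.

Key step: step 5

Remark: C2 of the target is read as S (O1 > aryl > C3 > H); 5 (S) and 6 (R) have the same spatial arrangement, because only the CIP rank of the alkynyl group changes. The sense of induction in step 2 is assigned by analogy with other aryl aldehydes and would be checked on 6 (chiral HPLC, MTPA esters), with the ligand enantiomer exchanged if needed.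

**Route**

Step 1
Reactants: 1 4-hydroxybenzaldehyde
Product: 2 4-formylphenyl pivalate
Conditions: PivCl (1.1 equiv), Et3N, DMAP (cat.), CH2Cl2, 0 °C → rt
Reagents that add atoms: pivaloyl chloride, CC(C)(C)C(Cl)=O
Why: DMAP-catalysed O-acylation of the phenol leaves the aldehyde untouched and turns the strongly donating hydroxyl into an acyloxy group that later disfavours ionisation at the benzylic carbon.

Step 2
Reactants: 2 4-formylphenyl pivalate; 3 trimethylsilylacetylene
Product: 5 (S)-4-[1-hydroxy-3-(trimethylsilyl)prop-2-yn-1-yl]phenyl pivalate, via ethyl(trimethylsilylethynyl)zinc 4 (not isolated)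
Conditions: 3 (2.2 equiv), Et2Zn (2 equiv), toluene, reflux; then (R)-BINOL (20 mol%), Ti(OiPr)4 (50 mol%), Et2O, rt; then 2, rt; 1 M HCl work-up
Reagents that add atoms: none
Why: Catalytic enantioselective alkynylation of an aryl aldehyde by an alkynylzinc under BINOL–titanium control, in which the (R)-ligand is expected to deliver the alkynyl group to the Re face of the formyl group and so set the carbinol centre as S (the silylalkynyl group outranks the aryl group), while the hindered aryl pivalate is inert to the organozinc.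

Step 3
Reactants: 5 (S)-4-[1-hydroxy-3-(trimethylsilyl)prop-2-yn-1-yl]phenyl pivalate
Product: 6 (R)-4-(1-hydroxyprop-2-yn-1-yl)phenyl pivalate
Conditions: TBAF (1.1 equiv), AcOH (1.2 equiv), THF, 0 °C
Reagents that add atoms: none
Why: Fluoride-induced protodesilylation of the alkynylsilane, buffered with acetic acid so that the aryl ester survives, touches no bond at the carbinol carbon, and the descriptor changes from S to R only because ethynyl ranks below aryl.

Step 4
Reactants: 6 (R)-4-(1-hydroxyprop-2-yn-1-yl)phenyl pivalate; 7 3,5-bis(benzyloxy)phenol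
Product: 8 (S)-4-{1-[3,5-bis(benzyloxy)phenoxy]prop-2-yn-1-yl}phenyl pivalate
Conditions: PPh3 (1.3 equiv), DIAD (1.3 equiv), toluene, 0 °C → rt
Reagents that add atoms: none
Why: Mitsunobu etherification, in which the phenoxide of 7 displaces the oxyphosphonium group in an SN2 step with inversion and so converts the R carbinol into the S aryl ether, SN1 leakage being limited by the acyloxy-substituted aryl group and the non-polar solvent.

Step 5
Reactants: 8 (S)-4-{1-[3,5-bis(benzyloxy)phenoxy]prop-2-yn-1-yl}phenyl pivalate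
Product: 9 (S)-4-[5,7-bis(benzyloxy)-2H-chromen-2-yl]phenyl pivalate
Conditions: [(JohnPhos)Au(NCMe)]SbF6 (2–5 mol%), CH2Cl2, 0 °C → rt, exclusion of light
Reagents that add atoms: none
Why: Cationic gold(I) binds the terminal alkyne as a π-complex, the arene carbon ortho to the ether oxygen and para to a benzyloxy group attacks the terminal alkyne carbon anti to gold to give an arenium/vinylgold intermediate, and rearomatisation followed by protodeauration releases the 2H-chromene and the catalyst. The closest known reaction type is the gold(I)-catalysed intramolecular hydroarylation of aryl propargyl ethers to 2H-chromenes, a Friedel–Crafts alkenylation. The pyran ring closes in the 6-endo-dig mode, the 5-exo alternative (attack at the internal alkyne carbon) leading to a strained exocyclic alkylidene dihydrobenzofuran. No stereocentre is created, and C2 keeps the S configuration because the O1–C2 bond is never broken and the CIP order O > aryl > C3 is unchanged. Regioselectivity on the arene needs no control, since the two carbons ortho to the ether oxygen are related by the local symmetry of the 3,5-bis(benzyloxy)phenoxy group. The selectivity that must be secured is hydroarylation over ionisation of the propargylic C–O bond, for which the acylated B ring (a poor cation stabiliser), the weakly coordinating counter-ion, the non-polar solvent and the low temperature are chosen.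

Step 6
Reactants: 9 (S)-4-[5,7-bis(benzyloxy)-2H-chromen-2-yl]phenyl pivalate
Product: 10 (S)-4-[5,7-bis(benzyloxy)chroman-2-yl]phenyl pivalate
Conditions: 2-nitrobenzenesulfonyl hydrazide (NBSH, 4 equiv), Et3N, CH2Cl2, rt, dark
Reagents that add atoms: none
Why: Diimide released from the sulfonyl hydrazide at room temperature transfers two hydrogen atoms in a concerted syn fashion to the cis-disubstituted C3=C4 bond without hydrogenolysis of the benzyl ethers or of the allylic, benzylic O1–C2 bond, and no stereocentre arises because C3 and C4 become methylene groups.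

Step 7
Reactants: 10 (S)-4-[5,7-bis(benzyloxy)chroman-2-yl]phenyl pivalate
Product: 11 (S)-4-[5,7-bis(benzyloxy)-8-iodochroman-2-yl]phenyl pivalate
Conditions: NIS (1.05 equiv), DMF, 0 °C → rt, dark
Reagents that add atoms: N-iodosuccinimide, O=C1CCC(=O)N1I
Why: Electrophilic aromatic iodination of the trioxygenated A ring is directed to C8 (ortho to O1 and O7, para to O5) and away from C6, which lies between two benzyloxy groups, in line with the C8 selectivity known for N-halosuccinimides on 5,7-di-O-benzylated flavans.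

Step 8
Reactants: 11 (S)-4-[5,7-bis(benzyloxy)-8-iodochroman-2-yl]phenyl pivalate; 12 1-(benzyloxy)-4-ethynylbenzene
Product: 13 (S)-4-{5,7-bis(benzyloxy)-8-[(4-benzyloxyphenyl)ethynyl]chroman-2-yl}phenyl pivalate
Conditions: 12 (1.3 equiv), Pd(PPh3)2Cl2 (5 mol%), CuI (10 mol%), Et3N, DMF, 70 °C, degassed
Reagents that add atoms: none
Why: Sonogashira coupling of the aryl iodide with the terminal alkyne (oxidative addition, transmetallation from the copper acetylide, reductive elimination) under a tertiary amine that does not cleave the aryl pivalate and involves no bond at C2.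

Step 9
Reactants: 13 (S)-4-{5,7-bis(benzyloxy)-8-[(4-benzyloxyphenyl)ethynyl]chroman-2-yl}phenyl pivalate
Product: 14 (S)-4-{5,7-bis(benzyloxy)-8-[2-(4-benzyloxyphenyl)-2-oxoacetyl]chroman-2-yl}phenyl pivalate
Conditions: PdCl2 (10 mol%), DMSO, 140 °C
Reagents that add atoms: dimethyl sulfoxide, CS(C)=O
Why: Palladium(II)-catalysed oxidation of a diarylalkyne to a 1,2-diketone, in which DMSO attacks the Pd-activated alkyne twice as the oxygen donor and leaves as dimethyl sulfide, under conditions to which benzyl ethers, the aryl ester and the saturated flavan are inert.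

Step 10
Reactants: 14 (S)-4-{5,7-bis(benzyloxy)-8-[2-(4-benzyloxyphenyl)-2-oxoacetyl]chroman-2-yl}phenyl pivalate
Product: 15 (S)-4-{5,7-dihydroxy-8-[2-(4-hydroxyphenyl)-2-oxoacetyl]chroman-2-yl}phenyl pivalate
Conditions: BCl3 (8 equiv), pentamethylbenzene (10 equiv), CH2Cl2, −78 °C; MeOH quench at −78 °C
Reagents that add atoms: none
Why: Lewis-acid debenzylation of aryl benzyl ethers in the presence of a non-Lewis-basic cation scavenger, which takes up the benzyl cations by Friedel–Crafts alkylation and spares the dione and the ester, the pivalate being kept on the B ring at this stage so that heterolysis of the benzylic O1–C2 bond stays unfavourable.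

Step 11
Reactants: 15 (S)-4-{5,7-dihydroxy-8-[2-(4-hydroxyphenyl)-2-oxoacetyl]chroman-2-yl}phenyl pivalate
Product: 16 1-[(2S)-5,7-dihydroxy-2-(4-hydroxyphenyl)chroman-8-yl]-2-(4-hydroxyphenyl)ethane-1,2-dione
Conditions: K2CO3 (4 equiv), MeOH, 0 °C → rt, argon; then 1 M HCl to pH 4
Reagents that add atoms: none
Why: Base-mediated transesterification (methanolysis) of the aryl pivalate with the phenoxide as leaving group, run cold, without air and with prompt acidification so that the dione is spared and C2 cannot epimerise through a quinone methide.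

**Compound list**

1 | 4-hydroxybenzaldehyde | O=Cc1ccc(O)cc1 | starting material
2 | 4-formylphenyl pivalate | O=Cc1ccc(OC(=O)C(C)(C)C)cc1 | intermediate
3 | trimethylsilylacetylene | C#C[Si](C)(C)C | starting material
4 | ethyl(trimethylsilylethynyl)zinc | CC[Zn]C#C[Si](C)(C)C | intermediate (not isolated)
5 | (S)-4-[1-hydroxy-3-(trimethylsilyl)prop-2-yn-1-yl]phenyl pivalate | O[C@@H](c1ccc(OC(=O)C(C)(C)C)cc1)C#C[Si](C)(C)C | intermediate
6 | (R)-4-(1-hydroxyprop-2-yn-1-yl)phenyl pivalate | O[C@@H](c1ccc(OC(=O)C(C)(C)C)cc1)C#C | intermediate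
7 | 3,5-bis(benzyloxy)phenol | Oc1cc(OCc2ccccc2)cc(OCc2ccccc2)c1 | starting material
8 | (S)-4-{1-[3,5-bis(benzyloxy)phenoxy]prop-2-yn-1-yl}phenyl pivalate | c1c(OCc2ccccc2)cc(OCc2ccccc2)cc1O[C@H](c1ccc(OC(=O)C(C)(C)C)cc1)C#C | intermediate
9 | (S)-4-[5,7-bis(benzyloxy)-2H-chromen-2-yl]phenyl pivalate | c1c(OCc2ccccc2)cc(OCc2ccccc2)c2c1O[C@H](c1ccc(OC(=O)C(C)(C)C)cc1)C=C2 | intermediate
10 | (S)-4-[5,7-bis(benzyloxy)chroman-2-yl]phenyl pivalate | c1c(OCc2ccccc2)cc(OCc2ccccc2)c2c1O[C@H](c1ccc(OC(=O)C(C)(C)C)cc1)CC2 | intermediate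
11 | (S)-4-[5,7-bis(benzyloxy)-8-iodochroman-2-yl]phenyl pivalate | Ic1c(OCc2ccccc2)cc(OCc2ccccc2)c2c1O[C@H](c1ccc(OC(=O)C(C)(C)C)cc1)CC2 | intermediate
12 | 1-(benzyloxy)-4-ethynylbenzene | C#Cc1ccc(OCc2ccccc2)cc1 | starting material
13 | (S)-4-{5,7-bis(benzyloxy)-8-[(4-benzyloxyphenyl)ethynyl]chroman-2-yl}phenyl pivalate | c1cc(OCc2ccccc2)ccc1C#Cc1c(OCc2ccccc2)cc(OCc2ccccc2)c2c1O[C@H](c1ccc(OC(=O)C(C)(C)C)cc1)CC2 | intermediate
14 | (S)-4-{5,7-bis(benzyloxy)-8-[2-(4-benzyloxyphenyl)-2-oxoacetyl]chroman-2-yl}phenyl pivalate | O=C(C(=O)c1c(OCc2ccccc2)cc(OCc2ccccc2)c2c1O[C@H](c1ccc(OC(=O)C(C)(C)C)cc1)CC2)c1ccc(OCc2ccccc2)cc1 | intermediate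
15 | (S)-4-{5,7-dihydroxy-8-[2-(4-hydroxyphenyl)-2-oxoacetyl]chroman-2-yl}phenyl pivalate | O=C(C(=O)c1c(O)cc(O)c2c1O[C@H](c1ccc(OC(=O)C(C)(C)C)cc1)CC2)c1ccc(O)cc1 | intermediate
16 | 1-[(2S)-5,7-dihydroxy-2-(4-hydroxyphenyl)chroman-8-yl]-2-(4-hydroxyphenyl)ethane-1,2-dione | O=C(C(=O)c1c(O)cc(O)c2c1O[C@H](c1ccc(O)cc1)CC2)c1ccc(O)cc1 | target

**Step count and risks**

Total: 11 steps. Longest linear sequence: 11 steps (1 → 16); 3, 7 and 12 are purchased and enter in steps 2, 4 and 8.

Step 5 (key step). The π-acid may ionise the propargylic C–O bond instead of activating the alkyne, which would erode the enantiomeric purity or fragment the ether. The catalyst may also be tied up as a gold acetylide, and the electron-rich chromene may dimerise under acid. The fallback makes the same C4–C4a bond by a Friedel–Crafts closure on a carbonyl group. It sets out from 8. Hydroboration of the terminal alkyne with dicyclohexylborane (THF, 0 °C) should give the alkenylborane 4-{(1S,2E)-1-[3,5-bis(benzyloxy)phenoxy]-3-(dicyclohexylboranyl)prop-2-en-1-yl}phenyl pivalate F1. Oxidation in the same flask with H2O2 at pH 7 (phosphate buffer) should give the aldehyde (S)-4-{1-[3,5-bis(benzyloxy)phenoxy]-3-oxopropyl}phenyl pivalate F2. The crude aldehyde is treated with TFA and Et3SiH in CH2Cl2 at −20 °C, so that the activated arene attacks the protonated formyl group to give the flavan-4-ol 4-[(2S)-5,7-bis(benzyloxy)-4-hydroxychroman-2-yl]phenyl pivalate F3 (both C4 epimers, not isolated). Its C4 cation, stabilised by the ortho and para oxygens, is then reduced by the silane. The fallback returns to the route at 10, and steps 5 and 6 are no longer needed.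

Step 10. Boron trichloride, chelated between the C8 carbonyl and O1, may heterolyse the benzylic O1–C2 bond. That would racemise C2 or open the pyran ring with capture by the scavenger. The fallback removes the benzyl groups by hydrogenolysis before any reducible group is present and replaces them by groups that leave under the conditions of step 11. It sets out from 10 and proceeds as follows:

- Hydrogenolysis (H2, Pd/C, EtOAc) should give (S)-4-(5,7-dihydroxychroman-2-yl)phenyl pivalate F4.
- Silylation (TBSCl, imidazole, DMF) should give (S)-4-[5,7-bis(tert-butyldimethylsilyloxy)chroman-2-yl]phenyl pivalate F5.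
- Iodination with NIS should give (S)-4-[5,7-bis(tert-butyldimethylsilyloxy)-8-iodochroman-2-yl]phenyl pivalate F6, C6 being screened by two silyloxy groups.
- Sonogashira coupling with commercially available tert-butyl(4-ethynylphenoxy)dimethylsilane should give (S)-4-{5,7-bis(tert-butyldimethylsilyloxy)-8-[(4-(tert-butyldimethylsilyloxy)phenyl)ethynyl]chroman-2-yl}phenyl pivalate F7.
- Oxidation of the alkyne (buffered KMnO4 in aqueous acetone, or as in step 9) should give (S)-4-{5,7-bis(tert-butyldimethylsilyloxy)-8-[2-(4-(tert-butyldimethylsilyloxy)phenyl)-2-oxoacetyl]chroman-2-yl}phenyl pivalate F8.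
- Methanolysis with K2CO3 in MeOH then removes the three aryl silyl ethers and the pivalate in one operation, and the fallback returns to the route at 16.

Step 9. The ortho benzyloxy oxygen may attack the Pd-activated alkyne, giving a benzofuran with loss or transfer of benzyl, or oxygen transfer to the doubly ortho-substituted alkyne may stall. The fallback builds the dione without an alkyne and sets out from 11. Iodine–lithium exchange (n-BuLi, THF, −78 °C) should give {(2S)-5,7-bis(benzyloxy)-2-[4-(pivaloyloxy)phenyl]chroman-8-yl}lithium F9. This is added to N,N'-dimethoxy-N,N'-dimethyloxamide to give, after work-up, the α-keto N-methoxy-N-methyl amide (S)-4-{5,7-bis(benzyloxy)-8-[2-(methoxy(methyl)amino)-2-oxoacetyl]chroman-2-yl}phenyl pivalate F10. Addition of commercial (4-benzyloxyphenyl)magnesium bromide (THF, −78 → 0 °C) to the amide carbonyl, whose chelated adduct collapses only on work-up, returns to the route at 14. This also bypasses the hindered coupling of step 8.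

Further compounds
F1 | step 5 | 4-{(1S,2E)-1-[3,5-bis(benzyloxy)phenoxy]-3-(dicyclohexylboranyl)prop-2-en-1-yl}phenyl pivalate | c1c(OCc2ccccc2)cc(OCc2ccccc2)cc1O[C@H](c1ccc(OC(=O)C(C)(C)C)cc1)/C=C/B(C1CCCCC1)C1CCCCC1
F2 | step 5 | (S)-4-{1-[3,5-bis(benzyloxy)phenoxy]-3-oxopropyl}phenyl pivalate | c1c(OCc2ccccc2)cc(OCc2ccccc2)cc1O[C@H](c1ccc(OC(=O)C(C)(C)C)cc1)CC=O
F3 | step 5 | 4-[(2S)-5,7-bis(benzyloxy)-4-hydroxychroman-2-yl]phenyl pivalate (C4 epimers) | c1c(OCc2ccccc2)cc(OCc2ccccc2)c2c1O[C@H](c1ccc(OC(=O)C(C)(C)C)cc1)CC2O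
F4 | step 10 | (S)-4-(5,7-dihydroxychroman-2-yl)phenyl pivalate | c1c(O)cc(O)c2c1O[C@H](c1ccc(OC(=O)C(C)(C)C)cc1)CC2
F5 | step 10 | (S)-4-[5,7-bis(tert-butyldimethylsilyloxy)chroman-2-yl]phenyl pivalate | c1c(O[Si](C)(C)C(C)(C)C)cc(O[Si](C)(C)C(C)(C)C)c2c1O[C@H](c1ccc(OC(=O)C(C)(C)C)cc1)CC2
F6 | step 10 | (S)-4-[5,7-bis(tert-butyldimethylsilyloxy)-8-iodochroman-2-yl]phenyl pivalate | Ic1c(O[Si](C)(C)C(C)(C)C)cc(O[Si](C)(C)C(C)(C)C)c2c1O[C@H](c1ccc(OC(=O)C(C)(C)C)cc1)CC2
F7 | step 10 | (S)-4-{5,7-bis(tert-butyldimethylsilyloxy)-8-[(4-(tert-butyldimethylsilyloxy)phenyl)ethynyl]chroman-2-yl}phenyl pivalate | CC(C)(C)[Si](C)(C)Oc1ccc(cc1)C#Cc1c(O[Si](C)(C)C(C)(C)C)cc(O[Si](C)(C)C(C)(C)C)c2c1O[C@H](c1ccc(OC(=O)C(C)(C)C)cc1)CC2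
F8 | step 10 | (S)-4-{5,7-bis(tert-butyldimethylsilyloxy)-8-[2-(4-(tert-butyldimethylsilyloxy)phenyl)-2-oxoacetyl]chroman-2-yl}phenyl pivalate | CC(C)(C)[Si](C)(C)Oc1ccc(cc1)C(=O)C(=O)c1c(O[Si](C)(C)C(C)(C)C)cc(O[Si](C)(C)C(C)(C)C)c2c1O[C@H](c1ccc(OC(=O)C(C)(C)C)cc1)CC2
F9 | step 9 | {(2S)-5,7-bis(benzyloxy)-2-[4-(pivaloyloxy)phenyl]chroman-8-yl}lithium | [Li]c1c(OCc2ccccc2)cc(OCc2ccccc2)c2c1O[C@H](c1ccc(OC(=O)C(C)(C)C)cc1)CC2
F10 | step 9 | (S)-4-{5,7-bis(benzyloxy)-8-[2-(methoxy(methyl)amino)-2-oxoacetyl]chroman-2-yl}phenyl pivalate | CON(C)C(=O)C(=O)c1c(OCc2ccccc2)cc(OCc2ccccc2)c2c1O[C@H](c1ccc(OC(=O)C(C)(C)C)cc1)CC2
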